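Time is the axis on which the elm flask and the earlier cedar flask can be laid side by side.

common to all: starting material 16 mM; catalyst 20 mol%; added ligand 1.8 mM
- elm: coupling partner 0.70 equiv; the very flask that is asked about, followed so far
- cedar: coupling partner 1 equiv; run made earlier
- flask: coupling partner 0.700 equiv

- elm (time / min: product / %, starting material / %): 0.500: 0.2, 97.0; 0.667: 0.9, 95.4; 1.00: 1.6, 93.8; 1.50: 1.9, 90.5; 2.50: 5.2, 84.8; 4.00: 11.2, 77.4; 6.00: 18.1, 67.5
- cedar (time / min: product / %, starting material / %): 0.500: 0.6, 96.5; 1.50: 3.3, 90.2; 3.00: 9.5, 82.5; 5.00: 17.5, 72.9; 6.00: 21.7, 68.0; 8.00: 28.7, 59.6; 10.0: 35.3, 52.2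

(readings scatter by 0.3 percentage points)

- factor on the rate of making product when 50% of the starting material are converted if catalyst is charged twice over
- factor on the rate when 50% of the starting material are converted if catalyst is charged at 4 mol% instead

- the numbers in the tables scatter with a standard deviation of 0.3 percentage points
- no earlier run changes the charge of catalyst; that part of a forecast is a guess

Starting material falls first order at nearly the same pace in both flasks, 0.0647 /min in cedar and 0.0659 /min in elm, although their partner charges differ. The elm flask therefore reaches the moment asked about at

ln(2) / 0.0647 /min = 10.7 min.

Product in elm starts almost flat, with 0.2% at 0.500 min, then bends upward to 18.1% at 6.00 min. Counting one coupling partner in each product, my reckoning puts the level of this curve at the partner charge, 0.700 equiv.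

No run varies the catalyst, so my own reckoning rests on an assumption: the rate at a fixed conversion follows the catalyst not held by added ligand. In elm, added ligand is the limiting reagent of that binding, 1.8 mM against 3.20 mM of catalyst. The balance gives the uncovered catalyst, the catalyst charged minus the added ligand, taken one to one:

uncovered catalyst = 3.20 mM − 1.8 mM = 1.40 mM

doubled charge: (2 × 3.20 mM − 1.8 mM) / 1.40 mM = 3.29

At 4 mol% the charge is 0.640 mM, less than the added ligand, so the one-to-one balance comes out at zero uncovered catalyst. With no binding, the factors are 2 and 0.200. My bracket therefore runs from 2 to 3.29 for doubling and from zero to 0.200 for 4 mol%.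

The forecast gives 1.7 (range 1 to 2.2) and 0.25 (range 0.15 to 0.5), and says that “doubling may give less than” the linear factor. There it differs from my bracket.

The simulation gives 2.77 and 0.141.

    coupling partner + catalyst + intermediate → catalyst + product (k = 20000 /M²/min)
    catalyst + added ligand ⇌ idle complex, settled at all times (K = 930 /M)
    starting material + catalyst → catalyst + intermediate (k = 32.0 /M/min)
    coupling partner ⇌ dormant form (K = 1.60, k = 0.0510 /min)

Both factors lie inside the bracket and outside the forecast's ranges, and at 15.0 min the elm flask holds 63.3% of its catalyst unbound, above the one-to-one uncovered share of 43.8%, with 36.7% as idle complex. At that time the coupling partner has a half-life of 4.8 min by the product step, shorter than the 14 min by the forward step to dormant form alone, while intermediate, made 1.58 times faster than used up, stands at 22.3%.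

The numbers in the tables come from a simulation with made-up constants, noise included.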